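(The numbers in the tables stem from a simulated flask for an exercise, noise included.)

If your hunch was that a slower feed of partner would buy more target, I tested it on the two earlier runs before giving you a number, and I doubted it.

| setting | Friday's | Tuesday's | alder | birch | oak | elm |
|---|---|---|---|---|---|---|
| substrate | 0.050 M | 0.20 M | 0.10 M | 0.10 M | 0.10 M | 0.10 M |
| partner | 0.105 M (fed, over 0.12 min) | 0.105 M (fed, over 0.12 min) | 0.105 M (fed, over 0.12 min) | 0.105 M (fed, over 0.25 min) | 0.105 M (fed, over 0.50 min) | 0.105 M (fed, over 1.0 min) |
| free catalyst | 0.20 mM | 0.20 mM | 0.20 mM | 0.20 mM | 0.20 mM | 0.20 mM |
| remark | run made earlier; the fed solution adds 1.0 times the starting volume | run made earlier; the fed solution adds 1.0 times the starting volume | the fed solution adds 1.0 times the starting volume | the fed solution adds 1.0 times the starting volume | the fed solution adds 1.0 times the starting volume | the fed solution adds 1.0 times the starting volume |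
| time |  |  | 15 min | 15 min | 15 min | 15 min |

- Friday's (time / min: target / %, substrate / %): 2.00: 21.2, 78.9; 4.00: 38.2, 61.1; 6.00: 51.3, 48.6; 8.00: 60.6, 39.7; 10.0: 66.8, 32.8; 12.0: 71.1, 27.8; 15.0: 75.7, 23.9
- Tuesday's (time / min: target / %, substrate / %): 1.33: 4.9, 94.7; 2.00: 7.7, 92.3; 3.00: 10.5, 88.9; 4.00: 13.4, 86.2; 6.00: 17.3, 82.6; 10.0: 20.8, 79.7; 15.0: 21.3, 78.7

(scatter of a reading: 0.3 percentage points)

- a species is counted by the substrate in it: one spent catalyst counts as two
- charges are per starting volume, the dose included; the dosed solution carries all of it
- the numbers in the tables scatter with a standard deviation of 0.3 percentage points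
- steps under discussion: substrate + free catalyst -> catalyst intermediate A; partner + catalyst intermediate A -> catalyst intermediate B; catalyst intermediate B -> released group + catalyst intermediate C; catalyst intermediate C <-> catalyst intermediate D; catalyst intermediate D -> free catalyst + target; catalyst intermediate A + target -> spent catalyst
- "hardly changes" means that all values lie within two and a half points (for a concentration: within two and a half percent of the largest)

- amount of target at the end, in percent of the substrate charged for alder, birch, oak, elm, in this order
- how the row runs (falls, then rises / falls all the way / rises, then falls / rises all the way / hardly changes)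

I started from Tuesday's run. Its target crept from 20.8% to 21.3% over the last readings while 78.7% of its substrate still stood, so I took it that the catalyst had stopped, not the supply. I therefore defined a capacity, the concentration of target that one charge of catalyst makes before it is lost, and read it as Tuesday's last target times Tuesday's substrate charge: 0.0426 M. Friday's run, at 0.0379 M, was still climbing below it. The new flasks carried the same catalyst and partner as Tuesday's, and the partner charge stood above the capacity, so partner was not the limiting reagent. For 0.10 M of substrate that read as a ceiling of about 42.6%, with the scatter of Tuesday's reading in it.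

I treated the feed as a small correction to this. The longest feed delayed the average partner by 0.500 min, short against 15 min. So I committed to a flat row just under my ceiling. The forecast stood somewhat lower, at 40.6%, 40.5%, 40.3% and 40%, a row that hardly changes: “The yield therefore drops by only a few tenths of a point”.

The simulation gave 41.9%, 41.9%, 41.9% and 41.7%, a row that hardly changes.

    substrate + free catalyst → catalyst intermediate A (k = 48.0 L mol⁻¹ s⁻¹)
    partner + catalyst intermediate A → catalyst intermediate B (k = 56.0 L mol⁻¹ s⁻¹)
    catalyst intermediate B → released group + catalyst intermediate C (k = 1.90 s⁻¹)
    catalyst intermediate C ⇌ catalyst intermediate D (K = 0.980, k = 83.0 s⁻¹)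
    catalyst intermediate D → free catalyst + target (k = 5.60 s⁻¹)
    catalyst intermediate A + target → spent catalyst (k = 0.920 L mol⁻¹ s⁻¹)

The loss of catalyst intermediate A with target to spent catalyst is the main reason alder ended there: the same alder run without that step gave 77.5% against 41.9%. At 15.0 min, alder held 95.7% of its catalyst as spent catalyst, and its target had used 98.4% of the capacity. Elm, fed over 1.0 min, held 95.5% as spent catalyst and had used 97.9%.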